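**Retrosynthetic overview**
1. Target 23 ⇐ epoxy-spiro[4.5]decenone 21: an acid-triggered 1,2-shift of C1 from the spiro carbon to the epoxide carbon enlarges the cyclopentane to ring B and releases the ring A catechol (ring B is formed last, from a five-membered ring).
2. 21 ⇐ benzylic acetate 17: fluoride-triggered para-quinone methide formation, ipso (para) attack of the ring A phenoxide (cyclopentane formed first), then nucleophilic epoxidation.
3. 17 ⇐ lactone 13 + aldehyde 7: aldol addition and LiAlH4 reduction (sets C2), then silylation and acetylation.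
4. 13 ⇐ 7 + maleic anhydride 8: Wittig olefination, Rh-catalysed asymmetric hydrogenation (sets C3), ester-selective reduction.
5. 7 ⇐ catechol 1 + glyoxylic acid 3: methylation, para-formylation, silylation; both aryl rings come from 7.

Assumption: the tetralin locants of the target (C1 aryl-bearing carbon, C2 and C3 hydroxymethyl carbons, C4 CH2, C4a–C8a benzo carbons; ring A = benzo ring, ring B = saturated ring, ring C = pendant aryl) are used for the same atoms in all intermediates.

**Step 1**
Reactants: 1 catechol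
Product: 2 guaiacol
Conditions: MeI (0.8 equiv), K2CO3, acetone, 56 °C
Reagents that add atoms: iodomethane, CI
Why: Williamson ether synthesis on the monophenoxide, with MeI as the limiting reagent so that mono-methylation dominates and excess catechol is recovered by base extraction; no stereocenter.

**Step 2**
Reactants: 2 guaiacol; 3 glyoxylic acid
Product: 6 vanillin, via 4-hydroxy-3-methoxymandelic acid 4 (not isolated), via (4-hydroxy-3-methoxyphenyl)glyoxylic acid 5 (not isolated)
Conditions: NaOH, H2O, 30 °C; then CuSO4 (cat.), air, 95 °C; then H2SO4, 60 °C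
Reagents that add atoms: none
Why: Electrophilic aromatic hydroxyalkylation of the phenoxide para to OH, copper-catalysed aerobic oxidation of the mandelate and decarboxylation of the aryl glyoxylic acid on acidification (the technical vanillin synthesis); no stereocenter is kept.

**Step 3**
Reactants: 6 vanillin
Product: 7 3-methoxy-4-(triisopropylsilyloxy)benzaldehyde
Conditions: TIPSCl, imidazole, DMF, 23 °C
Reagents that add atoms: chlorotriisopropylsilane, CC(C)[Si](Cl)(C(C)C)C(C)C
Why: Imidazole-promoted silyl ether formation; the aryl TIPS ether survives the later ylide, hydride and enolate steps and is cleaved by fluoride exactly when the phenoxides are needed.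

**Step 4**
Reactants: 7 3-methoxy-4-(triisopropylsilyloxy)benzaldehyde; 8 maleic anhydride
Product: 11 (E)-aryl itaconate half-ester, via phosphoranylidene succinic anhydride 9 (not isolated), via ylide half-ester 10 (not isolated)
Conditions: 8, PPh3, acetone, 23 °C; MeOH, 23 °C; then 7, toluene, 90 °C
Reagents that add atoms: methanol, CO
Why: Wittig olefination with the ester-stabilised ylide (the Wittig variant of the Stobbe condensation) gives the E alkene with the free acid on the CH2 arm, as needed for directed hydrogenation.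

**Step 5**
Reactants: 11 (E)-aryl itaconate half-ester
Product: 12 (R)-2-arylmethyl succinic acid 1-methyl ester
Conditions: [Rh(cod)((S,S)-Et-DuPhos)]BF4 (1 mol%), H2 (5 bar), NaOMe (0.1 equiv), MeOH, 23 °C
Reagents that add atoms: none
Why: Rh-bisphospholane asymmetric hydrogenation of a Stobbe-type itaconate half-ester; chelation of carboxylate and alkene to Rh lets the (S,S) ligand deliver H2 to one face, which sets C3 as R (the ligand antipode would be used if the sense proved opposite).

**Step 6**
Reactants: 12 (R)-2-arylmethyl succinic acid 1-methyl ester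
Product: 13 (R)-4-[3-methoxy-4-(triisopropylsilyloxy)benzyl]dihydrofuran-2(3H)-one
Conditions: KOH (1.0 equiv), EtOH, 0 °C; CaCl2, NaBH4, −10 → 23 °C; then 2 M HCl
Reagents that add atoms: none
Why: Chemoselective borohydride reduction (Ca(BH4)2 reduces the ester but not the potassium carboxylate) followed by acid lactonisation; C3 is not touched.

**Step 7**
Reactants: 13 (R)-benzyl lactone; 7 3-methoxy-4-(triisopropylsilyloxy)benzaldehyde
Product: 15 (2R,3R)-triol, via lithium aldolate lactone 14 (not isolated)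
Conditions: LiN(iPr)2, THF, −78 °C; 7, −78 °C; then LiAlH4, −78 → 0 °C; H2O work-up
Reagents that add atoms: none
Why: Lithium enolate aldol addition in which the aldehyde adds anti to the C3 benzyl group (C2 set trans to C3), followed in the same flask by LiAlH4 reduction of the lactone before retro-aldol can occur; the carbinol carbon C1 is left as an epimer mixture because it becomes planar in step 9.

**Step 8**
Reactants: 15 (2R,3R)-triol
Product: 17 benzylic acetate bis-TBS ether, via bis-silyl ether alcohol 16 (not isolated)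
Conditions: TBSCl (2.1 equiv), imidazole, CH2Cl2, 0 °C; then Ac2O, Et3N, DMAP (cat.), 23 °C
Reagents that add atoms: tert-butyldimethylsilyl chloride, CC(C)(C)[Si](C)(C)Cl; acetic anhydride, CC(=O)OC(C)=O
Why: Sterically controlled silylation (primary OH over the hindered secondary benzylic OH) and then DMAP-catalysed acetylation put the leaving group on C1 only; no stereocenter changes.

**Step 9**
Reactants: 17 benzylic acetate bis-TBS ether
Product: 21 epoxy-spirodienone, via bisphenolate acetate 18 (not isolated), via para-quinone methide 19 (not isolated), via spirodienone 20 (not isolated)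
Conditions: Bu4NF (2.05 equiv), THF (0.01 M), −78 → −30 °C; then t-BuOOH, DBU, −30 → 0 °C; AcOH
Reagents that add atoms: tert-butyl hydroperoxide, CC(C)(C)OO
Why: Fluoride desilylation gives both phenoxides, the ring C phenoxide expels acetate (1,6-elimination) to the para-quinone methide, and the ring A phenoxide, whose only activated carbon within reach of C1 is its para carbon, closes the cyclopentane by 5-exo 1,6-addition (Winstein Ar1-5 type dearomatising alkylation) with the C1 aryl trans to the C2 substituent (least hindered, reversible); Weitz–Scheffer epoxidation then takes the unsubstituted enone, not the methoxy enone, from the face anti to C1.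

**Step 10**
Reactants: 21 epoxy-spirodienone
Product: 23 target CNP0219328.1, via bis-silyl catechol tetralin 22 (not isolated)
Conditions: Sc(OTf)3 (20 mol%), CH2Cl2/(CF3)2CHOH 4:1, −40 → 0 °C; then MeOH, HCl (0.1 M), 23 °C
Reagents that add atoms: none
Why: Proposed new method: Sc chelation of the epoxy ketone weakens the distal C8a–O bond, and the anti-periplanar C4a–C1 bond (benzylic, para-hydroxyphenyl-substituted, high migratory aptitude) shifts to C8a with retention at C1 (S, trans to C2); this enlarges the cyclopentane to ring B and fixes the C1–C8a regiochemistry, the methoxy-stabilised C4a cation loses H8a and the 6-hydroxy-2,4-dienone tautomerises to the ring A catechol, after which acidic methanol removes the TBS ethers; the closest known reactions are the dienone–phenol rearrangement of spiro[4.5]decadienones to tetralins, the semipinacol rearrangement of 2,3-epoxy alcohols and the arene oxide NIH shift.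

**Compound list**
1 | catechol | Oc1ccccc1O | starting material
2 | guaiacol (2-methoxyphenol) | COc1ccccc1O | intermediate
3 | glyoxylic acid | O=CC(=O)O | starting material
4 | 4-hydroxy-3-methoxymandelic acid (racemic) | COc1cc(C(O)C(=O)O)ccc1O | intermediate
5 | (4-hydroxy-3-methoxyphenyl)glyoxylic acid | COc1cc(C(=O)C(=O)O)ccc1O | intermediate
6 | vanillin | COc1cc(C=O)ccc1O | intermediate
7 | 3-methoxy-4-(triisopropylsilyloxy)benzaldehyde | COc1cc(C=O)ccc1O[Si](C(C)C)(C(C)C)C(C)C | intermediate
8 | maleic anhydride | O=C1C=CC(=O)O1 | starting material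
9 | (triphenylphosphoranylidene)succinic anhydride | O=C1CC(=P(c2ccccc2)(c2ccccc2)c2ccccc2)C(=O)O1 | intermediate
10 | methyl hydrogen (triphenylphosphoranylidene)succinate, ylide carbon bearing CO2Me | COC(=O)C(CC(=O)O)=P(c1ccccc1)(c1ccccc1)c1ccccc1 | intermediate
11 | (E)-3-(methoxycarbonyl)-4-[3-methoxy-4-(triisopropylsilyloxy)phenyl]but-3-enoic acid | COC(=O)/C(CC(=O)O)=C/c1ccc(O[Si](C(C)C)(C(C)C)C(C)C)c(OC)c1 | intermediate
12 | (R)-3-(methoxycarbonyl)-4-[3-methoxy-4-(triisopropylsilyloxy)phenyl]butanoic acid | COC(=O)[C@@H](CC(=O)O)Cc1ccc(O[Si](C(C)C)(C(C)C)C(C)C)c(OC)c1 | intermediate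
13 | (R)-4-[3-methoxy-4-(triisopropylsilyloxy)benzyl]dihydrofuran-2(3H)-one | O=C1OC[C@H](Cc2ccc(O[Si](C(C)C)(C(C)C)C(C)C)c(OC)c2)C1 | intermediate
14 | lithium alkoxide of (3S,4R)-3-{hydroxy[3-methoxy-4-(triisopropylsilyloxy)phenyl]methyl}-4-[3-methoxy-4-(triisopropylsilyloxy)benzyl]dihydrofuran-2(3H)-one (trans lactone, both carbinol epimers) | O=C1OC[C@H](Cc2ccc(O[Si](C(C)C)(C(C)C)C(C)C)c(OC)c2)[C@H]1C([O-])c1ccc(O[Si](C(C)C)(C(C)C)C(C)C)c(OC)c1.[Li+] | intermediate
15 | (2R,3R)-2-{hydroxy[3-methoxy-4-(triisopropylsilyloxy)phenyl]methyl}-3-[3-methoxy-4-(triisopropylsilyloxy)benzyl]butane-1,4-diol (both carbinol epimers) | COc1cc(C[C@@H](CO)[C@@H](C(O)c2ccc(O[Si](C(C)C)(C(C)C)C(C)C)c(OC)c2)CO)ccc1O[Si](C(C)C)(C(C)C)C(C)C | intermediate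
16 | 1,4-bis-O-TBS ether of 15 (benzylic OH free) | COc1cc(C[C@@H](CO[Si](C)(C)C(C)(C)C)[C@@H](C(O)c2ccc(O[Si](C(C)C)(C(C)C)C(C)C)c(OC)c2)CO[Si](C)(C)C(C)(C)C)ccc1O[Si](C(C)C)(C(C)C)C(C)C | intermediate
17 | (2R,3R)-4-(tert-butyldimethylsilyloxy)-2-[(tert-butyldimethylsilyloxy)methyl]-3-[3-methoxy-4-(triisopropylsilyloxy)benzyl]-1-[3-methoxy-4-(triisopropylsilyloxy)phenyl]butyl acetate (both C1 epimers) | COc1cc(C[C@@H](CO[Si](C)(C)C(C)(C)C)[C@@H](C(OC(C)=O)c2ccc(O[Si](C(C)C)(C(C)C)C(C)C)c(OC)c2)CO[Si](C)(C)C(C)(C)C)ccc1O[Si](C(C)C)(C(C)C)C(C)C | intermediate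
18 | bisphenol corresponding to 17 (both TIPS groups removed), present as its bis(tetrabutylammonium) phenolate | COc1cc(C[C@@H](CO[Si](C)(C)C(C)(C)C)[C@@H](C(OC(C)=O)c2ccc(O)c(OC)c2)CO[Si](C)(C)C(C)(C)C)ccc1O | intermediate
19 | para-quinone methide: 4-[(2R,3R)-4-(tert-butyldimethylsilyloxy)-2-[(tert-butyldimethylsilyloxy)methyl]-3-(4-hydroxy-3-methoxybenzyl)butylidene]-2-methoxycyclohexa-2,5-dien-1-one (ring A as phenolate) | COC1=CC(=C[C@@H](CO[Si](C)(C)C(C)(C)C)[C@H](CO[Si](C)(C)C(C)(C)C)Cc2ccc(O)c(OC)c2)C=CC1=O | intermediate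
20 | (1S,2R,3R)-2,3-bis[(tert-butyldimethylsilyloxy)methyl]-1-(4-hydroxy-3-methoxyphenyl)-7-methoxyspiro[4.5]deca-6,9-dien-8-one (all-trans cyclopentane, both spiro epimers) | O=C1C=CC2(C=C1OC)C[C@@H](CO[Si](C)(C)C(C)(C)C)[C@H](CO[Si](C)(C)C(C)(C)C)[C@H]2c1ccc(O)c(OC)c1 | intermediate
21 | 9,10-epoxide of 20: (1S,2R,3R)-2,3-bis[(tert-butyldimethylsilyloxy)methyl]-9,10-epoxy-1-(4-hydroxy-3-methoxyphenyl)-7-methoxyspiro[4.5]dec-6-en-8-one (epoxide oxygen anti to C1, both spiro epimers) | O=C1C2OC2C3(C=C1OC)C[C@@H](CO[Si](C)(C)C(C)(C)C)[C@H](CO[Si](C)(C)C(C)(C)C)[C@H]3c1ccc(O)c(OC)c1 | intermediate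
22 | (1S,2R,3R)-2,3-bis[(tert-butyldimethylsilyloxy)methyl]-7,8-dihydroxy-1-(4-hydroxy-3-methoxyphenyl)-6-methoxy-1,2,3,4-tetrahydronaphthalene | COc1cc([C@H]2c3c(cc(OC)c(O)c3O)C[C@@H](CO[Si](C)(C)C(C)(C)C)[C@@H]2CO[Si](C)(C)C(C)(C)C)ccc1O | intermediate
23 | (1S,2R,3R)-7,8-dihydroxy-1-(4-hydroxy-3-methoxyphenyl)-2,3-bis(hydroxymethyl)-6-methoxy-1,2,3,4-tetrahydronaphthalene (CNP0219328.1) | COc1cc([C@H]2c3c(cc(OC)c(O)c3O)C[C@@H](CO)[C@@H]2CO)ccc1O | target

**Step count**
Total steps: 10. Longest linear sequence: 10 (steps 1–10; aldehyde 7 enters twice, at steps 4 and 7).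

**Three steps most likely to fail**

Step 10 (the proposed new ring expansion). Risks are acyl migration or C4 migration in place of C1, and fragmentation of the C1–C4a bond to a quinone methide. The fallback uses known reactions only; it sets out from spirodienone 20 (isolated after the fluoride stage of step 9, without epoxidation) and comes back to the route at 22. The only free phenol of 20 is acylated with pivaloyl chloride (Et3N, DMAP) to give the pivalate spirodienone F1. A classical acid dienone–phenol rearrangement (CF3CO2H, CH2Cl2, 0 °C; C1 shifts to the ring carbon para to OMe, the minor regioisomer is separated) gives the 7-hydroxy-6-methoxytetralin pivalate F2, in which ring A now carries the only free phenol. NBS (CH2Cl2, −40 °C) brominates ortho to that phenol at C8 to give the 8-bromotetralin pivalate F3. Copper-catalysed hydroxylation (CuI, 1,10-phenanthroline, KOH, DMSO/H2O, 100 °C) exchanges Br for OH and cleaves the pivalate to give 22, which is desilylated as in step 10.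

Step 9 (spirocyclisation and epoxidation). Risks are direct six-ring closure at the ring A carbon para to OMe (which gives the tetralin lacking the C8 oxygen), quinone methide oligomerisation, and retro-addition before the epoxide forms. The fallback drops the spiro strategy, installs the third ring A oxygen early and closes ring B by a conventional Friedel–Crafts reaction; it sets out from lactone 13 and comes back at 23. Bu4NF gives the phenol lactone F4; NBS gives the ortho-bromophenol lactone F5; hydroxylation (CuI, 1,10-phenanthroline, KOH, DMSO/H2O, then HCl to relactonise) gives the catechol lactone F6; t-Bu2Si(OTf)2 and 2,6-lutidine give the silylene-protected lactone F7. Aldol addition to 7 (LiN(iPr)2, THF, −78 °C) gives the hydroxybenzyl lactone F8. CF3CO2H in CH2Cl2 closes ring B para to OMe with the C1 aryl trans to C2, and HF·pyridine then removes the silyl groups to give the triphenol tetralin lactone F9. LiAlH4 reduces F9 to 23.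

Step 2 (one-pot para-formylation). Risks are ortho condensation, double condensation and incomplete oxidation in the telescoped sequence. The fallback replaces the formylation by halogen–metal exchange; it sets out from guaiacol 2 and comes back at 7. NBS (MeCN, 0 °C) gives 4-bromo-2-methoxyphenol F10; TIPSCl and imidazole give the bromoaryl silyl ether F11; n-BuLi (THF, −78 °C) and then DMF give 7.

**Further compounds**
F1 | step 10 | 4-[(1S,2R,3R)-2,3-bis[(tert-butyldimethylsilyloxy)methyl]-7-methoxy-8-oxospiro[4.5]deca-6,9-dien-1-yl]-2-methoxyphenyl pivalate (both spiro epimers) | O=C1C=CC2(C=C1OC)C[C@@H](CO[Si](C)(C)C(C)(C)C)[C@H](CO[Si](C)(C)C(C)(C)C)[C@H]2c1ccc(OC(=O)C(C)(C)C)c(OC)c1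
F2 | step 10 | 4-[(1S,2R,3R)-2,3-bis[(tert-butyldimethylsilyloxy)methyl]-7-hydroxy-6-methoxy-1,2,3,4-tetrahydronaphthalen-1-yl]-2-methoxyphenyl pivalate | COc1cc([C@H]2c3cc(O)c(OC)cc3C[C@@H](CO[Si](C)(C)C(C)(C)C)[C@@H]2CO[Si](C)(C)C(C)(C)C)ccc1OC(=O)C(C)(C)C
F3 | step 10 | 4-[(1S,2R,3R)-8-bromo-2,3-bis[(tert-butyldimethylsilyloxy)methyl]-7-hydroxy-6-methoxy-1,2,3,4-tetrahydronaphthalen-1-yl]-2-methoxyphenyl pivalate | COc1cc([C@H]2c3c(Br)c(O)c(OC)cc3C[C@@H](CO[Si](C)(C)C(C)(C)C)[C@@H]2CO[Si](C)(C)C(C)(C)C)ccc1OC(=O)C(C)(C)C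
F4 | step 9 | (R)-4-(4-hydroxy-3-methoxybenzyl)dihydrofuran-2(3H)-one | O=C1OC[C@H](Cc2ccc(O)c(OC)c2)C1
F5 | step 9 | (R)-4-(3-bromo-4-hydroxy-5-methoxybenzyl)dihydrofuran-2(3H)-one | O=C1OC[C@H](Cc2cc(Br)c(O)c(OC)c2)C1
F6 | step 9 | (R)-4-(3,4-dihydroxy-5-methoxybenzyl)dihydrofuran-2(3H)-one | O=C1OC[C@H](Cc2cc(O)c(O)c(OC)c2)C1
F7 | step 9 | (R)-4-[(2,2-di-tert-butyl-7-methoxy-1,3,2-benzodioxasilol-5-yl)methyl]dihydrofuran-2(3H)-one | O=C1OC[C@H](Cc2cc(OC)c3O[Si](C(C)(C)C)(C(C)(C)C)Oc3c2)C1
F8 | step 9 | (3S,4R)-4-[(2,2-di-tert-butyl-7-methoxy-1,3,2-benzodioxasilol-5-yl)methyl]-3-{hydroxy[3-methoxy-4-(triisopropylsilyloxy)phenyl]methyl}dihydrofuran-2(3H)-one (both carbinol epimers) | O=C1OC[C@H](Cc2cc(OC)c3O[Si](C(C)(C)C)(C(C)(C)C)Oc3c2)[C@H]1C(O)c1ccc(O[Si](C(C)C)(C(C)C)C(C)C)c(OC)c1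
F9 | step 9 | trans-fused lactone of (1S,2R,3R)-7,8-dihydroxy-1-(4-hydroxy-3-methoxyphenyl)-3-(hydroxymethyl)-6-methoxy-1,2,3,4-tetrahydronaphthalene-2-carboxylic acid | COc1cc([C@H]2c3c(cc(OC)c(O)c3O)C[C@H]3COC(=O)[C@H]23)ccc1O
F10 | step 2 | 4-bromo-2-methoxyphenol | COc1cc(Br)ccc1O
F11 | step 2 | (4-bromo-2-methoxyphenoxy)triisopropylsilane | COc1cc(Br)ccc1O[Si](C(C)C)(C(C)C)C(C)C
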